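# Gnetucleistol F (32): pyrone–alkyne Diels–Alder route

## Analysis of the target

Gnetucleistol F (32) is a stilbenolignan built on a 2,3-dihydrobenzofuran (O1, C2, C3, benzo ring B = C3a to C7a). C2 carries a 4-hydroxy-3,5-dimethoxyphenyl (syringyl) ring, C3 a hydroxymethyl group, C7 a methoxy group and C5 an (E)-3,5-dihydroxystyryl arm. There are only two stereocentres, C2 (R) and C3 (S); they are adjacent, both benzylic, and trans across the furan ring. The sensitive groups are the three free phenols, the electron-rich stilbene (acid, light, oxidants) and the C2–O1 bond, a benzylic ether para to a phenol that can open through a quinone methide. The molecule is small, so the difficulty lies not in length but in fixing the absolute configuration of the trans diad without an oxidative phenol coupling and in assembling ring B, whose six positions all differ (O1 at C7a, OMe at C7, H at C6, carbon at C5, H at C4, C3 at C3a). The strategy rests on reading C7a(O)–C7(OMe)–C6(H)–C5(C) as C3–C4–C5–C6 of a 3,4-dioxygenated, 6-substituted 2-pyrone, with C3a and C4 as the two carbons of a terminal alkyne that hangs from the pyrone C3 oxygen through the O1–C2–C3 chain. The stereochemical problem thereby becomes an acyclic two-centre problem, and the arene substitution problem becomes a cycloaddition whose orientation the tether dictates.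

## Retrosynthetic reasoning

**Protecting groups (32 from 31).** The three phenols and the primary alcohol are freed last and together. Free phenols would quench the carbanion used for the olefin and would not survive the carbenoid and thermal steps. In 31 all four oxygens carry acid-labile groups (three MOM ethers, one TBS ether), so one acid treatment should suffice.

**Stilbene double bond (31 from 24 and 29).** The C=C bond is the only link between the resorcinol ring and the rest. Cutting it gives aldehyde 24 and phosphonate 29, which is reached from ester 25 through 26, 27 and 28. A Horner–Wadsworth–Emmons reaction of the carbanion 30 is reliably E-selective, and placing the cut here keeps the heat- and acid-sensitive styryl unit out of the thermal key step.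

**Aldehyde mask (24 from 23).** The formyl carbon is carried as a dimethyl acetal, which is inert to carbenoids, mild base and heat, and is opened by very mild acid once ring B exists.

**Ring B and the furan ring (23 from 21).** The bonds C7a–C3a and C5–C4 are cut together. In the forward sense the pyrone of 21 (diene termini C3 and C6) adds across its own tethered alkyne to give the bridged lactone 22, and decarboxylative cycloreversion gives the arene. This places every substituent of ring B by construction, forms the dihydrofuran in the same event, and creates no stereocentre, so the preset C2/C3 diad only has to survive heat.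

**Pyrone ether (21 from 20, 19, then 12 and 18).** The bond between the pyrone C3 and the ether oxygen must be made with retention at the carbinol carbon. Displacement at that carbon by a pyrone oxygen would invert it, and at this electron-rich benzylic centre it would also risk ionisation. A base-mediated cross-coupling at pyrone C3 would expose the lactone and the 1,3-related silyl ether of 12 to alkoxide. The neutral alternative is insertion of the carbene carbon of diazo dione 18 into the O–H bond of 12. This does not touch the carbinol C–O bond and gives the 4-hydroxypyrone 19. The alkyne keeps its silyl cap through this step to shield it from the carbenoid. The cap is removed at the stage of 19, where the pyrone is protected against ring opening as its enolate (giving 20), and O-methylation then gives 21.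

**Pyrone nucleus (18 from 17, 16, then 13 and 14).** Diazo transfer to the hydroxypyrone 17 gives 18. The pyrone 17 is the lactone of the 3,5-dioxo ester 16, which comes from a Claisen acylation of the dianion 15 of acetoacetate 13 with ester 14. The acetal carbon is therefore in place from the start and no oxidation of a pyrone methyl group is needed.

**Stereodiad (12 from 11, 10, then 8 and 2).** The C2–C3 bond of the target is an aldol bond. The syn aldol of the enolate 9 of imide 8 with aldehyde 2 sets both centres in 10 under control of auxiliary 5. In 10 the alkynyl and hydroxyl groups are syn along the chain. Ring closure later ties the oxygen to the alkyne carbon, so the aryl and CH2O groups, which stay outside the furan ring, end up trans. Reduction to diol 11 and silylation of the primary hydroxyl give 12. Imide 8 comes from acid 4 (by oxidation of alcohol 3) and 5; aldehyde 2 is the MOM ether of 1.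

## Alternatives that were turned down

Alternative 1: asymmetric Prins reaction. The disconnection removes the C3–CH2O bond (and a temporary C2–O bond) from the (E)-diaryl olefin A2. In the forward step a confined chiral Brønsted acid would add formaldehyde A3 to the olefin A2 and close the trans-4,5-diaryl-1,3-dioxane A1.
- For: it is catalytic in chirality, needs no auxiliary, and starts from a flat olefin made by simple olefination. On the economy of chiral material it is stronger than the chosen route.
- Against: the catalyst must protonate and add at the right terminus of a 1,2-diaryl olefin whose attacking carbon bears an ester- and pivalate-deactivated, ortho-substituted ring. Such hindered stilbenes lie outside the styrene-type substrates for which confined acids are best suited. The benzylic C–O bond of A1 has the opposite sense to C2 of the target, so the furan must later be closed with inversion or through a benzylic cation, and C2 is then under thermodynamic rather than direct control. After the key step about seven operations remain (acetal cleavage, pivalate removal, ring closure, ester to aldehyde, olefination, deallylation).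
- Comparison: the chosen route uses a stoichiometric auxiliary but a predictable aldol, and only three steps follow its key step.

Alternative 2: flavanone ring contraction. The disconnection is the C3–C3a bond. In the forward step a hypervalent iodine oxidant in an acidic orthoester medium would attack the enol ether of flavanone A5 at C3; the fused aryl carbon would shift from C4 to C3, contracting the ring to the trans ester A4.
- For: the route to the dihydrobenzofuran core is short and uses cheap chalcone-type chemistry, and the aryl bromide allows a direct Heck-type attachment of the styryl arm. In step count it is as good as or better than the chosen route.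
- Against: the only source of absolute configuration is C2 of A5, a centre that can racemise by reversible retro-oxa-Michael opening under the acidic conditions of the rearrangement. With an oxygen-rich C2 aryl group, migration of that aryl group (isoflavone formation) competes with the desired shift, and the pivalate only partly suppresses it. C3 is set by thermodynamics alone.
- Comparison: the chosen route is longer but its stereocentres are set by an auxiliary-controlled aldol and are then never part of a reacting centre.

Alternative 3: Danheiser benzannulation. Ring B is disconnected at C7–C6, C5–C4 and C7–C7a. In the forward step photochemical Wolff rearrangement of diazoketone A7 would give a vinylketene that takes up siloxyalkyne A8 by (2+2) addition, four-electron ring opening and six-electron closure, giving phenol A6.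
- For: like the chosen route it builds ring B with full regiocontrol, and it runs at or near room temperature, which is milder than a thermal cycloaddition.
- Against: A7 is a chiral 2,3-dihydrofuran that already holds both stereocentres and an enol ether, so it is harder to make than the acyclic alcohol 12. In A6 C5 bears oxygen, not carbon, and C7 a free hydroxyl. Methylation, desilylation, triflation and a cross-coupling are therefore needed before deprotection.
- Comparison: the chosen route delivers C5 as a masked aldehyde and C7 as the methyl ether directly from the cycloaddition.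

Key step: step 13

## Route

Assumption: compounds 1, 3, 5, 13, 14 and 25 are taken as commercial. Acid 4 is made from alcohol 3 because direct C-silylation of but-3-ynoic acid would pass through an allene-prone polyanion.

Step 1
Reactants: 1 syringaldehyde
Product: 2 3,5-dimethoxy-4-(methoxymethoxy)benzaldehyde
Conditions: MOMCl, i-Pr2NEt, CH2Cl2, 0 °C → rt
Reagents that add atoms: chloromethyl methyl ether, COCCl
Why: O-alkylation of the hindered phenol (MOM protection), with the amine taking up HCl and the aldehyde untouched. The MOM ether should survive boron enolate, hydride, carbenoid, heat and base, and falls in the final acid step.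

Step 2
Reactants: 3 4-(trimethylsilyl)but-3-yn-1-ol
Product: 4 4-(trimethylsilyl)but-3-ynoic acid
Conditions: CrO3, H2SO4, H2O, acetone, 0 °C
Reagents that add atoms: water, O
Why: Jones oxidation of a primary alcohol through the aldehyde hydrate. The silyl-capped alkyne tolerates brief aqueous chromic acid, and the acidic medium does not isomerise the beta,gamma-alkynoic acid.

Step 3
Reactants: 4 4-(trimethylsilyl)but-3-ynoic acid; 5 (R)-4-benzyl-2-oxazolidinone
Product: 8 (R)-4-benzyl-3-[4-(trimethylsilyl)but-3-ynoyl]oxazolidin-2-one, via mixed pivalic anhydride 6 (not isolated), via lithium oxazolidinide 7 (not isolated)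
Conditions: 4, PivCl, Et3N, THF, −78 → 0 °C; 5, n-BuLi, THF, −78 °C; combine at −78 °C
Reagents that add atoms: none
Why: Standard N-acylation of the auxiliary through the mixed anhydride; the hindered pivaloyl carbonyl directs attack to the butynoyl carbonyl. Low temperature and the absence of free amine during acyl transfer should keep the propargylic CH2 from isomerising to an allene.

Step 4
Reactants: 8 (R)-4-benzyl-3-[4-(trimethylsilyl)but-3-ynoyl]oxazolidin-2-one; 2 3,5-dimethoxy-4-(methoxymethoxy)benzaldehyde
Product: 10 (R)-4-benzyl-3-{(2R,3R)-3-[3,5-dimethoxy-4-(methoxymethoxy)phenyl]-3-hydroxy-2-[(trimethylsilyl)ethynyl]propanoyl}oxazolidin-2-one, via Z boron enolate 9 (not isolated)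
Conditions: Bu2BOTf, i-Pr2NEt, CH2Cl2, −78 °C; then 2, −78 → −20 °C; pH 7 buffer, MeOH, H2O2, 0 °C
Reagents that add atoms: none
Why: Evans syn aldol. The Z boron enolate reacts through a Zimmerman–Traxler chair in which the aldehyde approaches the face opposite the benzyl group of the (R)-auxiliary, which sets C2 and C3 of 10 as (2R,3R) with alkynyl and hydroxyl syn. The closed transition state allows bond formation only at the alpha carbon, so the alkyne is retained.

Step 5
Reactants: 10 (R)-4-benzyl-3-{(2R,3R)-3-[3,5-dimethoxy-4-(methoxymethoxy)phenyl]-3-hydroxy-2-[(trimethylsilyl)ethynyl]propanoyl}oxazolidin-2-one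
Product: 11 (1R,2S)-1-[3,5-dimethoxy-4-(methoxymethoxy)phenyl]-2-[(trimethylsilyl)ethynyl]propane-1,3-diol
Conditions: LiBH4, MeOH (1 equiv), THF, 0 °C
Reagents that add atoms: none
Why: Reductive cleavage of the imide to the primary alcohol with release of the auxiliary; the hydride conditions are not basic enough for retro-aldol or epimerisation. The alkynyl carbon changes descriptor from R to S only because the CIP ranking of its neighbours changes.

Step 6
Reactants: 11 (1R,2S)-1-[3,5-dimethoxy-4-(methoxymethoxy)phenyl]-2-[(trimethylsilyl)ethynyl]propane-1,3-diol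
Product: 12 (1R,2S)-2-{[(tert-butyldimethylsilyl)oxy]methyl}-1-[3,5-dimethoxy-4-(methoxymethoxy)phenyl]-4-(trimethylsilyl)but-3-yn-1-ol
Conditions: TBSCl (1.05 equiv), imidazole, CH2Cl2, 0 °C
Reagents that add atoms: tert-butyldimethylsilyl chloride, CC(C)(C)[Si](C)(C)Cl
Why: Sterically controlled silylation; the primary hydroxyl reacts far faster than the hindered benzylic secondary one, which stays free for the ether formation.

Step 7
Reactants: 13 methyl acetoacetate; 14 methyl dimethoxyacetate
Product: 16 methyl 6,6-dimethoxy-3,5-dioxohexanoate, via acetoacetate dianion 15 (not isolated)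
Conditions: 13 (2 equiv), NaH, THF, 0 °C; n-BuLi, 0 °C; then 14 (1 equiv), 0 °C → rt; aq. NH4Cl
Reagents that add atoms: none
Why: Huckin–Weiler gamma-acylation (Claisen condensation). The terminal carbanion of the dianion is the most nucleophilic site and attacks the non-enolisable, alkoxy-activated ester 14; the second equivalent of dianion takes up the acidic proton of the product.

Step 8
Reactants: 16 methyl 6,6-dimethoxy-3,5-dioxohexanoate
Product: 17 6-(dimethoxymethyl)-4-hydroxy-2H-pyran-2-one
Conditions: DBU, toluene, 80 °C; then pH 5 phosphate buffer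
Reagents that add atoms: none
Why: Base-mediated lactonisation of a 3,5-dioxo ester: the C5 enolate oxygen attacks the ester carbonyl and methoxide leaves, giving the stabilised 4-hydroxy-2-pyrone. The buffered work-up spares the acetal.

Step 9
Reactants: 17 6-(dimethoxymethyl)-4-hydroxy-2H-pyran-2-one
Product: 18 3-diazo-6-(dimethoxymethyl)-2H-pyran-2,4(3H)-dione
Conditions: 4-AcNHC6H4SO2N3 (p-ABSA), Et3N, MeCN, 0 °C → rt
Reagents that add atoms: 4-acetamidobenzenesulfonyl azide, CC(=O)Nc1ccc(cc1)S(=O)(=O)N=[N+]=[N-]
Why: Regitz diazo transfer to the only doubly activated carbon (C3, between the lactone and ketone carbonyls), as practised on 4-hydroxy-2-pyrones and 4-hydroxycoumarins.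

Step 10
Reactants: 12 (1R,2S)-2-{[(tert-butyldimethylsilyl)oxy]methyl}-1-[3,5-dimethoxy-4-(methoxymethoxy)phenyl]-4-(trimethylsilyl)but-3-yn-1-ol; 18 3-diazo-6-(dimethoxymethyl)-2H-pyran-2,4(3H)-dione
Product: 19 3-{[(1R,2S)-2-{[(tert-butyldimethylsilyl)oxy]methyl}-1-[3,5-dimethoxy-4-(methoxymethoxy)phenyl]-4-(trimethylsilyl)but-3-yn-1-yl]oxy}-6-(dimethoxymethyl)-4-hydroxy-2H-pyran-2-one
Conditions: Rh2(OAc)4 (2 mol %), ClCH2CH2Cl, 70 °C, slow addition of 18 (1.5 equiv)
Reagents that add atoms: none
Why: Rh2(OAc)4 converts the cyclic diazo dione into an electrophilic carbenoid that the hydroxyl of 12 captures (oxonium ylide, then proton shift), the known O–H insertion of 2-diazo-1,3-dicarbonyl compounds. The carbinol C–O bond is never broken, so its configuration is kept. The medium is neutral, and the silyl cap keeps the alkyne from competing for the carbenoid.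

Step 11
Reactants: 19 3-{[(1R,2S)-2-{[(tert-butyldimethylsilyl)oxy]methyl}-1-[3,5-dimethoxy-4-(methoxymethoxy)phenyl]-4-(trimethylsilyl)but-3-yn-1-yl]oxy}-6-(dimethoxymethyl)-4-hydroxy-2H-pyran-2-one
Product: 20 3-{[(1R,2S)-2-{[(tert-butyldimethylsilyl)oxy]methyl}-1-[3,5-dimethoxy-4-(methoxymethoxy)phenyl]but-3-yn-1-yl]oxy}-6-(dimethoxymethyl)-4-hydroxy-2H-pyran-2-one
Conditions: K2CO3 (2.5 equiv), MeOH, 0 °C → rt; pH 5 buffer
Reagents that add atoms: none
Why: Methoxide-catalysed protodesilylation of the alkynylsilane; the TBS ether and MOM groups are stable. Under these conditions the pyrone is present as its 4-oxido anion, which resists nucleophilic ring opening.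

Step 12
Reactants: 20 3-{[(1R,2S)-2-{[(tert-butyldimethylsilyl)oxy]methyl}-1-[3,5-dimethoxy-4-(methoxymethoxy)phenyl]but-3-yn-1-yl]oxy}-6-(dimethoxymethyl)-4-hydroxy-2H-pyran-2-one
Product: 21 3-{[(1R,2S)-2-{[(tert-butyldimethylsilyl)oxy]methyl}-1-[3,5-dimethoxy-4-(methoxymethoxy)phenyl]but-3-yn-1-yl]oxy}-6-(dimethoxymethyl)-4-methoxy-2H-pyran-2-one
Conditions: Me2SO4, K2CO3, acetone, rt → 40 °C
Reagents that add atoms: dimethyl sulfate, COS(=O)(=O)OC
Why: O-Methylation of the ambident 4-hydroxy-2-pyrone anion; dimethyl sulfate with K2CO3 in acetone is the standard way to 4-methoxy-2-pyrones. The 2-methoxy-4-pyrone isomer is expected as the minor product and would be separated.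

Step 13
Reactants: 21 3-{[(1R,2S)-2-{[(tert-butyldimethylsilyl)oxy]methyl}-1-[3,5-dimethoxy-4-(methoxymethoxy)phenyl]but-3-yn-1-yl]oxy}-6-(dimethoxymethyl)-4-methoxy-2H-pyran-2-one
Product: 23 tert-butyl({(2R,3S)-5-(dimethoxymethyl)-2-[3,5-dimethoxy-4-(methoxymethoxy)phenyl]-7-methoxy-2,3-dihydro-1-benzofuran-3-yl}methoxy)dimethylsilane, via bridged bicyclic lactone 22 (not isolated)
Conditions: 1,2-Cl2C6H4 (0.01 M), BHT, 180 °C, sealed tube
Reagents that add atoms: none
Why: Intramolecular (4+2) cycloaddition of the 2-pyrone diene (termini C3 and C6) with the tethered terminal alkyne, then retro-(4+2) loss of CO2 from the 2-oxabicyclo[2.2.2]octadienone 22; the closest known reaction type is the thermal pyrone–alkyne Diels–Alder/decarboxylation benzannulation and its oxygen-tethered azine–alkyne relatives that give dihydrofuran-fused arenes. The internal alkyne carbon bonds to pyrone C3 (new C7a–C3a bond) and the terminal CH to pyrone C6 (new C5–C4 bond). The dihydrofuran closes as the five-membered ring fused to the bicycle, a terminus-tethered (type 1) intramolecular Diels–Alder closure through the three-atom O1–C2–C3 link, exo-dig with respect to the alkyne; ring B closes as the six-membered carbocycle through the two new sigma bonds and becomes aromatic on cycloreversion. No lasting stereocentre is formed: the two bridgehead centres of 22 (either pyrone face may react) disappear with CO2, and C2 and C3 lie outside the reacting pi systems and are not epimerisable under neutral heating. The selectivity needed is regiochemical only, and the short tether allows a single orientation, which puts OMe at C7, the acetal carbon at C5 and hydrogen at C4 and C6. The substituents on the tether (aryl at C2, CH2OTBS at C3) favour the folded conformer, and high dilution with BHT should suppress bimolecular pyrone reactions and radical pathways. Aromatisation makes the sequence irreversible.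

Step 14
Reactants: 23 tert-butyl({(2R,3S)-5-(dimethoxymethyl)-2-[3,5-dimethoxy-4-(methoxymethoxy)phenyl]-7-methoxy-2,3-dihydro-1-benzofuran-3-yl}methoxy)dimethylsilane
Product: 24 (2R,3S)-3-{[(tert-butyldimethylsilyl)oxy]methyl}-2-[3,5-dimethoxy-4-(methoxymethoxy)phenyl]-7-methoxy-2,3-dihydro-1-benzofuran-5-carbaldehyde
Conditions: PPTS (cat.), acetone/H2O, rt
Reagents that add atoms: water, O
Why: Acid-catalysed hydrolysis of an aryl dimethyl acetal, which with this weak acid is much faster than cleavage of aryl MOM ethers or of a primary TBS ether.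

Step 15
Reactants: 25 methyl 3,5-dihydroxybenzoate
Product: 26 methyl 3,5-bis(methoxymethoxy)benzoate
Conditions: MOMCl, i-Pr2NEt, CH2Cl2, 0 °C → rt
Reagents that add atoms: chloromethyl methyl ether, COCCl
Why: Twofold O-alkylation of the phenols (MOM protection), so that the later carbanion chemistry and the final deprotection use the same group as on the syringyl ring.

Step 16
Reactants: 26 methyl 3,5-bis(methoxymethoxy)benzoate
Product: 27 [3,5-bis(methoxymethoxy)phenyl]methanol
Conditions: LiAlH4, THF, 0 °C
Reagents that add atoms: none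
Why: Hydride reduction of the ester to the benzylic alcohol; MOM ethers are inert to LiAlH4.

Step 17
Reactants: 27 [3,5-bis(methoxymethoxy)phenyl]methanol
Product: 28 1-(bromomethyl)-3,5-bis(methoxymethoxy)benzene
Conditions: CBr4, PPh3, CH2Cl2, 0 °C
Reagents that add atoms: carbon tetrabromide, BrC(Br)(Br)Br
Why: Appel bromination under essentially neutral conditions, which spares the acid-labile MOM ethers.

Step 18
Reactants: 28 1-(bromomethyl)-3,5-bis(methoxymethoxy)benzene
Product: 29 diethyl [3,5-bis(methoxymethoxy)benzyl]phosphonate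
Conditions: P(OEt)3, 120 °C
Reagents that add atoms: triethyl phosphite, CCOP(OCC)OCC
Why: Michaelis–Arbuzov reaction of a benzylic bromide; the volatile bromoethane distils off.

Step 19
Reactants: 24 (2R,3S)-3-{[(tert-butyldimethylsilyl)oxy]methyl}-2-[3,5-dimethoxy-4-(methoxymethoxy)phenyl]-7-methoxy-2,3-dihydro-1-benzofuran-5-carbaldehyde; 29 diethyl [3,5-bis(methoxymethoxy)benzyl]phosphonate
Product: 31 tert-butyl({(2R,3S)-5-{(E)-2-[3,5-bis(methoxymethoxy)phenyl]ethenyl}-2-[3,5-dimethoxy-4-(methoxymethoxy)phenyl]-7-methoxy-2,3-dihydro-1-benzofuran-3-yl}methoxy)dimethylsilane, via potassium phosphonate carbanion 30 (not isolated)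
Conditions: 29, KOt-Bu, THF, 0 °C; then 24, 0 °C → rt
Reagents that add atoms: none
Why: Horner–Wadsworth–Emmons olefination. Reversible addition of the benzylic phosphonate carbanion and elimination from the favoured adduct should give the E stilbene. Neither ring stereocentre has an acidic hydrogen under these conditions.

Step 20
Reactants: 31 tert-butyl({(2R,3S)-5-{(E)-2-[3,5-bis(methoxymethoxy)phenyl]ethenyl}-2-[3,5-dimethoxy-4-(methoxymethoxy)phenyl]-7-methoxy-2,3-dihydro-1-benzofuran-3-yl}methoxy)dimethylsilane
Product: 32 gnetucleistol F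
Conditions: HCl (3 M aq.)/MeOH/THF, rt → 40 °C, degassed, dark
Reagents that add atoms: none
Why: Acidic methanolysis of the three MOM acetals and of the primary TBS ether in one operation. The trans diad is also the thermodynamically preferred arrangement, so mild acid should not erode it.

## Compound list

1 | syringaldehyde | COc1cc(C=O)cc(OC)c1O | starting material
2 | 3,5-dimethoxy-4-(methoxymethoxy)benzaldehyde | COCOc1c(OC)cc(C=O)cc1OC | intermediate
3 | 4-(trimethylsilyl)but-3-yn-1-ol | C[Si](C)(C)C#CCCO | starting material
4 | 4-(trimethylsilyl)but-3-ynoic acid | C[Si](C)(C)C#CCC(=O)O | intermediate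
5 | (R)-4-benzyl-2-oxazolidinone | O=C1OC[C@@H](Cc2ccccc2)N1 | starting material
6 | 4-(trimethylsilyl)but-3-ynoic pivalic anhydride | CC(C)(C)C(=O)OC(=O)CC#C[Si](C)(C)C | intermediate (not isolated)
7 | lithium (R)-4-benzyl-2-oxooxazolidin-3-ide | [Li+].O=C1OC[C@@H](Cc2ccccc2)[N-]1 | intermediate (not isolated)
8 | (R)-4-benzyl-3-[4-(trimethylsilyl)but-3-ynoyl]oxazolidin-2-one | O=C1OC[C@@H](Cc2ccccc2)N1C(=O)CC#C[Si](C)(C)C | intermediate
9 | (Z)-dibutylboron enolate of 8 | CCCCB(CCCC)O/C(=C\C#C[Si](C)(C)C)N1[C@H](Cc2ccccc2)COC1=O | intermediate (not isolated)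
10 | (R)-4-benzyl-3-{(2R,3R)-3-[3,5-dimethoxy-4-(methoxymethoxy)phenyl]-3-hydroxy-2-[(trimethylsilyl)ethynyl]propanoyl}oxazolidin-2-one | O=C1OC[C@@H](Cc2ccccc2)N1C(=O)[C@H](C#C[Si](C)(C)C)[C@@H](O)c1cc(OC)c(OCOC)c(OC)c1 | intermediate
11 | (1R,2S)-1-[3,5-dimethoxy-4-(methoxymethoxy)phenyl]-2-[(trimethylsilyl)ethynyl]propane-1,3-diol | OC[C@H](C#C[Si](C)(C)C)[C@@H](O)c1cc(OC)c(OCOC)c(OC)c1 | intermediate
12 | (1R,2S)-2-{[(tert-butyldimethylsilyl)oxy]methyl}-1-[3,5-dimethoxy-4-(methoxymethoxy)phenyl]-4-(trimethylsilyl)but-3-yn-1-ol | CC(C)(C)[Si](C)(C)OC[C@H](C#C[Si](C)(C)C)[C@@H](O)c1cc(OC)c(OCOC)c(OC)c1 | intermediate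
13 | methyl acetoacetate | CC(=O)CC(=O)OC | starting material
14 | methyl dimethoxyacetate | COC(OC)C(=O)OC | starting material
15 | sodium lithium dianion of methyl acetoacetate | [Na+].[Li+].COC(=O)[CH-]C(=O)[CH2-] | intermediate (not isolated)
16 | methyl 6,6-dimethoxy-3,5-dioxohexanoate | COC(OC)C(=O)CC(=O)CC(=O)OC | intermediate
17 | 6-(dimethoxymethyl)-4-hydroxy-2H-pyran-2-one | COC(OC)C1=CC(O)=CC(=O)O1 | intermediate
18 | 3-diazo-6-(dimethoxymethyl)-2H-pyran-2,4(3H)-dione | COC(OC)C1=CC(=O)C(=[N+]=[N-])C(=O)O1 | intermediate
19 | 3-{[(1R,2S)-2-{[(tert-butyldimethylsilyl)oxy]methyl}-1-[3,5-dimethoxy-4-(methoxymethoxy)phenyl]-4-(trimethylsilyl)but-3-yn-1-yl]oxy}-6-(dimethoxymethyl)-4-hydroxy-2H-pyran-2-one | COCOc1c(OC)cc([C@H](OC2=C(O)C=C(C(OC)OC)OC2=O)[C@H](CO[Si](C)(C)C(C)(C)C)C#C[Si](C)(C)C)cc1OC | intermediate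
20 | 3-{[(1R,2S)-2-{[(tert-butyldimethylsilyl)oxy]methyl}-1-[3,5-dimethoxy-4-(methoxymethoxy)phenyl]but-3-yn-1-yl]oxy}-6-(dimethoxymethyl)-4-hydroxy-2H-pyran-2-one | COCOc1c(OC)cc([C@H](OC2=C(O)C=C(C(OC)OC)OC2=O)[C@H](CO[Si](C)(C)C(C)(C)C)C#C)cc1OC | intermediate
21 | 3-{[(1R,2S)-2-{[(tert-butyldimethylsilyl)oxy]methyl}-1-[3,5-dimethoxy-4-(methoxymethoxy)phenyl]but-3-yn-1-yl]oxy}-6-(dimethoxymethyl)-4-methoxy-2H-pyran-2-one | COCOc1c(OC)cc([C@H](OC2=C(OC)C=C(C(OC)OC)OC2=O)[C@H](CO[Si](C)(C)C(C)(C)C)C#C)cc1OC | intermediate (precursor of the key step)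
22 | bridged 2-oxabicyclo[2.2.2]octadienone cycloadduct of 21, fused to the dihydrofuran (either bridgehead diastereomer) | COCOc1c(OC)cc(cc1OC)[C@@H]2OC34C(OC)=CC(C(OC)OC)(C=C3[C@H]2CO[Si](C)(C)C(C)(C)C)OC4=O | intermediate (not isolated)
23 | tert-butyl({(2R,3S)-5-(dimethoxymethyl)-2-[3,5-dimethoxy-4-(methoxymethoxy)phenyl]-7-methoxy-2,3-dihydro-1-benzofuran-3-yl}methoxy)dimethylsilane | COCOc1c(OC)cc([C@@H]2Oc3c(OC)cc(C(OC)OC)cc3[C@H]2CO[Si](C)(C)C(C)(C)C)cc1OC | intermediate (product of the key step)
24 | (2R,3S)-3-{[(tert-butyldimethylsilyl)oxy]methyl}-2-[3,5-dimethoxy-4-(methoxymethoxy)phenyl]-7-methoxy-2,3-dihydro-1-benzofuran-5-carbaldehyde | COCOc1c(OC)cc([C@@H]2Oc3c(OC)cc(C=O)cc3[C@H]2CO[Si](C)(C)C(C)(C)C)cc1OC | intermediate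
25 | methyl 3,5-dihydroxybenzoate | COC(=O)c1cc(O)cc(O)c1 | starting material
26 | methyl 3,5-bis(methoxymethoxy)benzoate | COCOc1cc(cc(OCOC)c1)C(=O)OC | intermediate
27 | [3,5-bis(methoxymethoxy)phenyl]methanol | COCOc1cc(CO)cc(OCOC)c1 | intermediate
28 | 1-(bromomethyl)-3,5-bis(methoxymethoxy)benzene | COCOc1cc(CBr)cc(OCOC)c1 | intermediate
29 | diethyl [3,5-bis(methoxymethoxy)benzyl]phosphonate | CCOP(=O)(OCC)Cc1cc(OCOC)cc(OCOC)c1 | intermediate
30 | potassium salt of the benzylic carbanion of 29 | [K+].CCOP(=O)(OCC)[CH-]c1cc(OCOC)cc(OCOC)c1 | intermediate (not isolated)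
31 | tert-butyl({(2R,3S)-5-{(E)-2-[3,5-bis(methoxymethoxy)phenyl]ethenyl}-2-[3,5-dimethoxy-4-(methoxymethoxy)phenyl]-7-methoxy-2,3-dihydro-1-benzofuran-3-yl}methoxy)dimethylsilane | COCOc1c(OC)cc([C@@H]2Oc3c(OC)cc(/C=C/c4cc(OCOC)cc(OCOC)c4)cc3[C@H]2CO[Si](C)(C)C(C)(C)C)cc1OC | intermediate
32 | gnetucleistol F, 5-{(E)-2-[(2R,3S)-2-(4-hydroxy-3,5-dimethoxyphenyl)-3-(hydroxymethyl)-7-methoxy-2,3-dihydro-1-benzofuran-5-yl]ethenyl}benzene-1,3-diol | COc1cc([C@@H]2Oc3c(OC)cc(/C=C/c4cc(O)cc(O)c4)cc3[C@H]2CO)cc(OC)c1O | target

## Step count and least certain steps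

Total: 20 steps. Longest linear sequence: 12 steps (steps 2, 3, 4, 5, 6, 10, 11, 12, 13, 14, 19, 20).

**Step 13 (key step).** The most likely failure is that the unactivated alkyne adds too slowly to the donor-substituted pyrone. Thermal ionisation or elimination at the benzylic pyronyl ether would then consume the substrate before cycloaddition. The fallback sets out from 21 and returns at 23. The terminal alkyne would be brominated (NBS, cat. AgNO3, acetone, rt) to 3-{[(1R,2S)-4-bromo-2-{[(tert-butyldimethylsilyl)oxy]methyl}-1-[3,5-dimethoxy-4-(methoxymethoxy)phenyl]but-3-yn-1-yl]oxy}-6-(dimethoxymethyl)-4-methoxy-2H-pyran-2-one F1. The bromoalkyne is a more polarised dienophile with a lower-lying acceptor orbital for the electron-rich pyrone and should undergo the same cycloaddition and CO2 loss at lower temperature. This would give tert-butyl({(2R,3S)-4-bromo-5-(dimethoxymethyl)-2-[3,5-dimethoxy-4-(methoxymethoxy)phenyl]-7-methoxy-2,3-dihydro-1-benzofuran-3-yl}methoxy)dimethylsilane F2. The halogen would then be removed by palladium-catalysed formate reduction (Pd(OAc)2, PPh3, HCO2Na, DMF, 80 °C), at a stage where no alkene is present, to give 23.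

**Step 10 (O–H insertion).** The hindered secondary alcohol may capture the carbenoid slowly, so that carbene dimerisation or attack on the electron-rich arene takes over. The fallback sets out from 17 and 12 and returns at 21, bypassing steps 11 and 12. Pyrone 17 would be O-methylated (Me2SO4, K2CO3, acetone) to 6-(dimethoxymethyl)-4-methoxy-2H-pyran-2-one F3 and iodinated at the nucleophilic C3 (NIS, MeCN) to 6-(dimethoxymethyl)-3-iodo-4-methoxy-2H-pyran-2-one F4. Copper-catalysed Ullmann-type C–O coupling of F4 with 12 (CuI, 3,4,7,8-tetramethyl-1,10-phenanthroline, Cs2CO3, toluene, 80 °C) forms the ether at the pyrone carbon and so retains the carbinol configuration. It would give 3-{[(1R,2S)-2-{[(tert-butyldimethylsilyl)oxy]methyl}-1-[3,5-dimethoxy-4-(methoxymethoxy)phenyl]-4-(trimethylsilyl)but-3-yn-1-yl]oxy}-6-(dimethoxymethyl)-4-methoxy-2H-pyran-2-one F5. Catalytic AgNO3 in aqueous acetone would then free the alkyne to give 21. The carbonate base (possible oxygen-to-oxygen silyl shift in 12, attack on the lactone) is the reason this is the second choice.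

**Step 4 (aldol).** The propargylic boron enolate or the doubly activated alpha centre of the aldolate may isomerise towards allenyl species or epimerise, which would lower the diastereomer ratio. The fallback sets out from 2 and returns at 12, bypassing steps 2 to 6. The ynone 1-[(tert-butyldimethylsilyl)oxy]-4-(trimethylsilyl)but-3-yn-2-one F6 would be made from lithium (trimethylsilyl)acetylide and the Weinreb amide of O-silylated glycolic acid. Noyori transfer hydrogenation (RuCl[(S,S)-TsDPEN](p-cymene), HCO2H/Et3N) would reduce it to (R)-1-[(tert-butyldimethylsilyl)oxy]-4-(trimethylsilyl)but-3-yn-2-ol F7; by analogy with 4-aryl-3-butyn-2-ones this catalyst enantiomer is expected to give this alcohol enantiomer. Mesylation (MsCl, Et3N) gives (R)-1-[(tert-butyldimethylsilyl)oxy]-4-(trimethylsilyl)but-3-yn-2-yl methanesulfonate F8. With Pd(OAc)2, PPh3 and Et2Zn in THF at −78 → −20 °C, F8 forms a chiral allenylzinc reagent by anti displacement, which adds to 2 through a cyclic transition state, so that the new C–C bond replaces the mesylate with overall inversion. This anti-selective Marshall propargylation should give 12 directly, because the anti relationship in that convention is the relationship present in 12.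

**Step 20 (deprotection).** Once the syringyl hydroxyl is free, acid may open or epimerise the C2–O1 bond through a quinone methide, and the electron-rich stilbene may oligomerise by a cationic path. The fallback sets out from 31 and returns at 32. Bu4NF in THF would remove only the silyl ether, giving {(2R,3S)-5-{(E)-2-[3,5-bis(methoxymethoxy)phenyl]ethenyl}-2-[3,5-dimethoxy-4-(methoxymethoxy)phenyl]-7-methoxy-2,3-dihydro-1-benzofuran-3-yl}methanol F9. The MOM ethers would then be cleaved under aprotic conditions by thiol-assisted Lewis acid (ZnBr2, n-PrSH, CH2Cl2, 0 °C), which avoids a protic strong acid altogether.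

## Further compounds

F1 | step 13 | 3-{[(1R,2S)-4-bromo-2-{[(tert-butyldimethylsilyl)oxy]methyl}-1-[3,5-dimethoxy-4-(methoxymethoxy)phenyl]but-3-yn-1-yl]oxy}-6-(dimethoxymethyl)-4-methoxy-2H-pyran-2-one | COCOc1c(OC)cc([C@H](OC2=C(OC)C=C(C(OC)OC)OC2=O)[C@H](CO[Si](C)(C)C(C)(C)C)C#CBr)cc1OC
F2 | step 13 | tert-butyl({(2R,3S)-4-bromo-5-(dimethoxymethyl)-2-[3,5-dimethoxy-4-(methoxymethoxy)phenyl]-7-methoxy-2,3-dihydro-1-benzofuran-3-yl}methoxy)dimethylsilane | COCOc1c(OC)cc([C@@H]2Oc3c(OC)cc(C(OC)OC)c(Br)c3[C@H]2CO[Si](C)(C)C(C)(C)C)cc1OC
F3 | step 10 | 6-(dimethoxymethyl)-4-methoxy-2H-pyran-2-one | COC(OC)C1=CC(OC)=CC(=O)O1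
F4 | step 10 | 6-(dimethoxymethyl)-3-iodo-4-methoxy-2H-pyran-2-one | COC(OC)C1=CC(OC)=C(I)C(=O)O1
F5 | step 10 | 3-{[(1R,2S)-2-{[(tert-butyldimethylsilyl)oxy]methyl}-1-[3,5-dimethoxy-4-(methoxymethoxy)phenyl]-4-(trimethylsilyl)but-3-yn-1-yl]oxy}-6-(dimethoxymethyl)-4-methoxy-2H-pyran-2-one | COCOc1c(OC)cc([C@H](OC2=C(OC)C=C(C(OC)OC)OC2=O)[C@H](CO[Si](C)(C)C(C)(C)C)C#C[Si](C)(C)C)cc1OC
F6 | step 4 | 1-[(tert-butyldimethylsilyl)oxy]-4-(trimethylsilyl)but-3-yn-2-one | CC(C)(C)[Si](C)(C)OCC(=O)C#C[Si](C)(C)C
F7 | step 4 | (R)-1-[(tert-butyldimethylsilyl)oxy]-4-(trimethylsilyl)but-3-yn-2-ol | CC(C)(C)[Si](C)(C)OC[C@H](O)C#C[Si](C)(C)C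
F8 | step 4 | (R)-1-[(tert-butyldimethylsilyl)oxy]-4-(trimethylsilyl)but-3-yn-2-yl methanesulfonate | CC(C)(C)[Si](C)(C)OC[C@H](OS(C)(=O)=O)C#C[Si](C)(C)C
F9 | step 20 | {(2R,3S)-5-{(E)-2-[3,5-bis(methoxymethoxy)phenyl]ethenyl}-2-[3,5-dimethoxy-4-(methoxymethoxy)phenyl]-7-methoxy-2,3-dihydro-1-benzofuran-3-yl}methanol | COCOc1c(OC)cc([C@@H]2Oc3c(OC)cc(/C=C/c4cc(OCOC)cc(OCOC)c4)cc3[C@H]2CO)cc1OC
A1 | alternative 1 | methyl 3-{(4S,5S)-4-[3,5-dimethoxy-4-(prop-2-en-1-yloxy)phenyl]-1,3-dioxan-5-yl}-5-methoxy-4-(pivaloyloxy)benzoate | C=CCOc1c(OC)cc([C@H]2OCOC[C@@H]2c3cc(C(=O)OC)cc(OC)c3OC(=O)C(C)(C)C)cc1OC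
A2 | alternative 1 | methyl 3-{(E)-2-[3,5-dimethoxy-4-(prop-2-en-1-yloxy)phenyl]ethenyl}-5-methoxy-4-(pivaloyloxy)benzoate | C=CCOc1c(OC)cc(/C=C/c2cc(C(=O)OC)cc(OC)c2OC(=O)C(C)(C)C)cc1OC
A3 | alternative 1 | formaldehyde | C=O
A4 | alternative 2 | methyl (2R,3R)-5-bromo-2-[3,5-dimethoxy-4-(pivaloyloxy)phenyl]-7-methoxy-2,3-dihydro-1-benzofuran-3-carboxylate | COc1cc([C@@H]2Oc3c(OC)cc(Br)cc3[C@H]2C(=O)OC)cc(OC)c1OC(=O)C(C)(C)C
A5 | alternative 2 | (2R)-6-bromo-2-[3,5-dimethoxy-4-(pivaloyloxy)phenyl]-8-methoxy-2,3-dihydro-4H-chromen-4-one | COc1cc([C@@H]2Oc3c(OC)cc(Br)cc3C(=O)C2)cc(OC)c1OC(=O)C(C)(C)C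
A6 | alternative 3 | (2R,3S)-3-{[(tert-butyldimethylsilyl)oxy]methyl}-2-[3,5-dimethoxy-4-(methoxymethoxy)phenyl]-5-[(triisopropylsilyl)oxy]-2,3-dihydro-1-benzofuran-7-ol | COCOc1c(OC)cc([C@@H]2Oc3c(O)cc(O[Si](C(C)C)(C(C)C)C(C)C)cc3[C@H]2CO[Si](C)(C)C(C)(C)C)cc1OC
A7 | alternative 3 | 2-diazo-1-[(4S,5R)-4-{[(tert-butyldimethylsilyl)oxy]methyl}-5-[3,5-dimethoxy-4-(methoxymethoxy)phenyl]-4,5-dihydrofuran-3-yl]ethan-1-one | COCOc1c(OC)cc([C@@H]2OC=C(C(=O)C=[N+]=[N-])[C@H]2CO[Si](C)(C)C(C)(C)C)cc1OC
A8 | alternative 3 | (ethynyloxy)triisopropylsilane | C#CO[Si](C(C)C)(C(C)C)C(C)C
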